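**Plan**
1. Retrosynthesis: the acetate, the right-hand exo-methylene and the C4 methyl (back to a C4 ketone) are removed first; the norbornene is then cut at C13′–C1 and C2–C3, which opens it to a 2-furylcarbinol (furan O between C2 and C4) whose carbinol carbon C3 sits on the spiro carbon C11′ bearing CH2I.
2. C11′–C13′ and C11′–C3 are cut next (alkylation, Claisen acylation) to a 13-nor left-half lactone 14 and a furoic acid 29.
3. Forward: ring A and its cis-lactone grow around (S)-citronellal (proline aldol, aldol condensation); the trans-lactone, the cycloheptane (one-carbon ring expansion) and the furan grow on (S)-carvone; the halves are joined, C11′ is made quaternary, and the key step closes the cyclopentene and then the norbornane.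
4. Enabling feature: ring C1–C5 of the norbornene is a disguised trans-4-hydroxy-5-alkylcyclopent-2-enone (O on C2 trans to the C3 substituent, C4 a temporary ketone, C1 the enone β-carbon), and C1 lies 1,3 to C3, so the CH2 on C11′ can bridge them; the furan is the temporary ring, the iodide the activating group.
5. Stereochemistry: C4′ and C7 from the terpenes; C7′/C8′ from L-proline; C8 by anti attack next to C7; C10 by a chiral CuH catalyst; C11′ by convex-face alkylation; C2/C3 by conrotation; C1 by the tether.

Key step: step 19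

Remark: locants C1–C15 (right half, guaiane numbering) and C1′–C15′ (left half, 1,10-seco-eudesmane numbering) are those of the target; centres that are erased later (C11, the carbinol C3, C5 after ring closure, C11′ in 31) are carried as mixtures and left open in the SMILES.

**Left half**

Step 1
Reactants: 1 (S)-citronellal
Product: 2 2-[(2S)-2,6-dimethylhept-5-en-1-yl]-1,3-dithiane
Conditions: HS(CH2)3SH, I2 (5 mol %), CH2Cl2, 0 °C
Reagents that add atoms: propane-1,3-dithiol (SCCCS)
Why: Iodine-catalysed dithioacetalisation should turn the aldehyde carbon (future C10′) into a Corey–Seebach acyl-anion equivalent under conditions too mild for the ene cyclisation of citronellal, leaving the C4′ centre untouched.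

Step 2
Reactants: 2 dithiane; 3 bromoacetaldehyde diethyl acetal
Product: 5 {2-[(2S)-2,6-dimethylhept-5-en-1-yl]-1,3-dithian-2-yl}acetaldehyde, via diethyl acetal 4 (not isolated)
Conditions: n-BuLi, THF/DMPU, −30 °C; 3, −78 → 0 °C; then 1 M HCl, THF, rt
Reagents that add atoms: water (O)
Why: Corey–Seebach alkylation of the 2-lithiodithiane with the primary bromide should attach C9′–C8′, and mild acetal hydrolysis then frees the aldehyde while dithiane and alkene survive.

Step 3
Reactants: 5 dithianyl acetaldehyde; 6 methyl 4-oxobutanoate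
Product: 8 cis-lactone aldehyde (2S,3S)-2-(dithianylmethyl)-5-oxooxolane-3-carbaldehyde, via anti-aldol adduct 7 (not isolated)
Conditions: L-proline (20 mol %), DMF, 4 °C, slow addition of 6; then PPTS, CH2Cl2, rt
Reagents that add atoms: none
Why: Proline enamine cross-aldol of the unhindered donor 6 with the neopentyl-type acceptor 5 should give the anti adduct, L-proline setting C7′ and C8′ through the hydrogen-bonded chair transition state (sense assumed by analogy with propanal donors), and lactonisation of an anti aldol necessarily gives the 2,3-cis lactone.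

Step 4
Reactants: 8 cis-lactone aldehyde
Product: 10 cis-fused enone lactone (ring A with C10′ ketone), via keto aldehyde 9 (not isolated)
Conditions: MeI, CaCO3, MeCN/H2O, 45 °C; then Bn2NH·CF3CO2H (20 mol %), toluene, 50 °C
Reagents that add atoms: water (O)
Why: S-Methylation/hydrolysis should unmask the C10′ ketone, and amine-salt-catalysed intramolecular aldol condensation (C5′ onto the C6′ aldehyde, the only six-ring mode) closes ring A, the weakly acidic catalyst avoiding β-elimination of the lactone oxygen and leaving the thermodynamically preferred cis ring fusion.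

Step 5
Reactants: 10 enone lactone
Product: 12 side-chain primary alcohol, via aldehyde 11 (not isolated)
Conditions: O3 (1 equiv), pyridine, CH2Cl2, −78 °C; Me2S; then NaBH(OAc)3, AcOH, 0 °C
Reagents that add atoms: ozone ([O-][O+]=O)
Why: Ozone should cleave the electron-rich trisubstituted side-chain alkene faster than the enone, and NaBH(OAc)3 then reduces only the aldehyde (chemoselective ozonolysis/reduction).

Step 6
Reactants: 12 alcohol
Product: 13 tert-butyldiphenylsilyl ether
Conditions: TBDPSCl, imidazole, DMF, rt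
Reagents that add atoms: tert-butyl(chloro)diphenylsilane (CC(C)(C)[Si](Cl)(c1ccccc1)c1ccccc1)
Why: Standard silylation gives a primary silyl ether robust to the acid, base and radical steps ahead and removable last with fluoride.

Step 7
Reactants: 13 silyl ether
Product: 14 left-half diene lactone (13-nor)
Conditions: Zn, CH2Br2, TiCl4, THF/CH2Cl2, 0 °C → rt
Reagents that add atoms: dibromomethane (BrCBr)
Why: Takai–Lombardo methylenation is non-basic, so the β-acyloxy ketone should not eliminate and the lactone carbonyl is not attacked, giving the exocyclic diene.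

**Right half**

Step 8
Reactants: 15 (S)-carvone
Product: 17 (4R,5S)-4-hydroxycarvone, via silyl dienol ether 16 (not isolated)
Conditions: KOt-Bu, THF, −78 → −20 °C; TBSCl; then dimethyldioxirane, acetone/CH2Cl2, −78 °C; then 1 M HCl, THF, 0 °C
Reagents that add atoms: tert-butyl(chloro)dimethylsilane (CC(C)(C)[Si](C)(C)Cl); dimethyldioxirane (CC1(C)OO1)
Why: Thermodynamic γ-deprotonation and O-silylation give the linear dienol ether, whose terminal double bond should be epoxidised anti to the neighbouring isopropenyl group (vinylogous Rubottom oxidation), so the C8 oxygen ends trans to C7.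

Step 9
Reactants: 17 hydroxy enone
Product: 18 triol
Conditions: 9-BBN (3.5 equiv), THF, 0 °C → rt; then NaOH, H2O2, 0 °C
Reagents that add atoms: hydrogen peroxide (OO)
Why: Excess 9-BBN should hydroborate the 1,1-disubstituted alkene at its terminus and reduce the enone carbonyl 1,2 (hydroboration–oxidation); both new centres are erased later.

Step 10
Reactants: 18 triol
Product: 19 trans-fused lactone enone
Conditions: TEMPO (20 mol %), PhI(OAc)2 (3.5 equiv), CH2Cl2/H2O, rt
Reagents that add atoms: none
Why: TEMPO/PhI(OAc)2 oxidises the primary alcohol first, the aldehyde is trapped by the C8 hydroxyl as a lactol and oxidised to the trans-fused lactone, and the allylic alcohol returns to the enone (oxidative lactonisation).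

Step 11
Reactants: 19 lactone enone
Product: 20 trimethylsilyl enol ether
Conditions: LiBH(s-Bu)3, THF, −78 °C; then TMSCl, Et3N, −78 → 0 °C
Reagents that add atoms: chlorotrimethylsilane (C[Si](C)(C)Cl)
Why: Conjugate hydride addition and O-silylation of the enolate (reductive silylation) should fix the enol ether regiospecifically toward the methyl-bearing carbon, the lactone being inert at −78 °C.

Step 12
Reactants: 20 silyl enol ether
Product: 21 siloxycyclopropane
Conditions: Et2Zn, CH2I2, CH2Cl2, 0 °C
Reagents that add atoms: diiodomethane (ICI)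
Why: Simmons–Smith cyclopropanation of the electron-rich enol ether installs the carbon that becomes C1; the face of addition is irrelevant.

Step 13
Reactants: 21 siloxycyclopropane
Product: 23 β-methylcycloheptenone lactone, via chloro ketone 22 (not isolated)
Conditions: FeCl3, DMF, 0 °C; then NaOAc, MeOH, 50 °C
Reagents that add atoms: iron trichloride (Cl[Fe](Cl)Cl)
Why: Ito–Saegusa ring expansion: one-electron oxidation by FeCl3 cleaves the internal cyclopropane bond to a tertiary radical that is chlorinated, and loss of HCl should give the conjugated enone with the carbonyl at C5.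

Step 14
Reactants: 23 cycloheptenone
Product: 26 hydroxymethylene ketone, via diphenylsilyl enol ether 24 (not isolated), via dimethyl acetal 25 (not isolated)
Conditions: CuCl (5 mol %), NaOt-Bu (5 mol %), (R)-p-tol-BINAP (5 mol %), Ph2SiH2, toluene, 0 °C; then HC(OMe)3, BF3·OEt2, CH2Cl2, −78 °C; then 1 M HCl, THF, rt
Reagents that add atoms: diphenylsilane ([SiH2](c1ccccc1)c1ccccc1); trimethyl orthoformate (COC(OC)OC); water (O)
Why: Ligand-controlled CuH conjugate reduction should deliver hydride to C10 on the face syn to the C8 oxygen (ligand antipode chosen accordingly) and leave the enol silane regiospecifically at C1, which a Mukaiyama reaction with the orthoformate converts into the formyl carbon C2.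

Step 15
Reactants: 26 hydroxymethylene ketone; 27 ethyl bromoacetate
Product: 29 furoic acid (right half), via ethyl ester 28 (not isolated)
Conditions: K2CO3, DMF, rt → 80 °C; then LiOH, THF/H2O, rt; then 1 M HCl
Reagents that add atoms: lithium hydroxide ([Li+].[OH-])
Why: O-Alkylation of the hydroxymethylene oxygen, intramolecular aldol condensation of the ester methylene onto the C5 ketone and dehydration (Rap–Stoermer-type furan synthesis) should give the furan with the carboxyl carbon C3 on C4 and C2 unsubstituted; saponification opens the lactone and acidification recloses it.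

**Union and key step**

Step 16
Reactants: 14 left-half lactone; 29 furoic acid
Product: 31 β-keto lactone, via acyl imidazolide 30 (not isolated)
Conditions: 29, 1,1′-carbonyldiimidazole, THF, rt; separately 14, LiN(SiMe3)2 (2.2 equiv), THF, −78 °C; then 30, −78 → −40 °C; NH4Cl
Reagents that add atoms: 1,1′-carbonyldiimidazole (O=C(n1ccnc1)n1ccnc1)
Why: Crossed Claisen C-acylation of the lithium enolate of 14 by the acyl imidazolide, which is far more electrophilic than the hindered lactone of 30, should forge C11′–C3; C11′ stays epimerisable.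

Step 17
Reactants: 31 β-keto lactone
Product: 32 iodomethyl β-keto lactone
Conditions: NaH, CH2I2 (5 equiv), THF/DMPU, 0 °C → rt
Reagents that add atoms: diiodomethane (ICI)
Why: C-Alkylation of the β-keto lactone enolate creates the quaternary C11′, the electrophile approaching the convex face anti to ring carbon C6′ on the neighbouring C7′, so CH2I (C13′) ends syn to H7′ as in the target.

Step 18
Reactants: 32 iodomethyl ketone
Product: 33 2-furylcarbinol
Conditions: NaBH4, CeCl3·7H2O, MeOH/THF, −40 °C
Reagents that add atoms: none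
Why: Luche reduction should reduce only the furyl ketone; both carbinol epimers are used because C3 is ionised in the next step.

Step 19
Reactants: 33 2-furylcarbinol
Product: 35 bridged hydroxy ketone (norbornanone), via hydroxycyclopentenone 34 (not isolated)
Conditions: Dy(OTf)3 (10 mol %), t-BuOH/H2O 5:1, 80 °C until 33 is consumed; then degas, (Me3Si)3SiH (1.5 equiv), AIBN (0.2 equiv), 80 °C, 0.01 M
Reagents that add atoms: water (O)
Why: Dy(OTf)3 ionises the furylcarbinol, water adds to the free α-position C2, the furan opens to a 1-hydroxypentadienyl cation and 4π conrotatory electrocyclisation forms C2–C3 (Piancatelli rearrangement) to give 34; the silyl radical then abstracts iodine and the primary C13′ radical adds 5-exo-trig to the enone β-carbon C1 (Giese-type conjugate addition), the α-keto radical being reduced by the silane. The cyclopentenone ring thus closes by cation electrocyclisation and the second five-membered ring of the norbornane by 5-exo-trig radical cyclisation; the closest precedents are Piancatelli/Michael cascades and the closure of 2-(cyclopent-2-enyl)ethyl radicals to norbornanes. C2 and C3 are set trans by conrotation of the out,out-cation, and the sense of rotation should be imposed by the C10 methyl and the C7 side chain on the lower face of the ring-fused cation, which send the bulky C11′ group to the upper face. C1 is set by the tether, since the CH2 radical can reach C1 only on the face that carries C11′ at C3, and the exo lactone carbonyl at the spiro centre follows from the fixed configurations of C11′ and C3. The step needs this torquoselectivity and also chemoselectivity: the initiator is added only after the carbinol is consumed so the iodide is not reduced early, and the nucleophilic radical attacks the electrophilic β-carbon C1 rather than C5. Keeping 34 in the flask avoids its dehydration, and once bridged C3 is a bridgehead that can no longer epimerise or eliminate.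

**Endgame**

Step 20
Reactants: 35 hydroxy ketone
Product: 37 vinyl iodide, via silyl hydrazone 36 (not isolated)
Conditions: TBSNHNHTBS, Sc(OTf)3 (1 mol %), CH2Cl2, rt; then I2, tetramethylguanidine, THF, 0 °C
Reagents that add atoms: 1,2-bis(tert-butyldimethylsilyl)hydrazine (CC(C)(C)[Si](C)(C)NN[Si](C)(C)C(C)(C)C); iodine (II)
Why: Barton vinyl iodide synthesis through the N-silyl hydrazone should place the double bond toward C5 because C3 is a bridgehead, and it needs neither a strong base nor a rearrangement-prone O-activation of the norbornanone.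

Step 21
Reactants: 37 vinyl iodide
Product: 38 C4-methyl alkene
Conditions: MeZnCl (3 equiv), Pd(PPh3)4 (5 mol %), THF, 50 °C
Reagents that add atoms: methylzinc chloride (C[Zn]Cl)
Why: Negishi coupling replaces iodine by the C4 methyl with the C4=C5 position retained; the organozinc tolerates both lactones and the free alcohol only consumes one equivalent.

Step 22
Reactants: 38 methyl alkene
Product: 40 α-methylene lactone, via phenyl selenide 39 (not isolated)
Conditions: LiN(i-Pr)2 (2.2 equiv), THF, −78 °C; PhSeCl (1.2 equiv); then H2O2, pyridine, CH2Cl2, 0 °C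
Reagents that add atoms: benzeneselenenyl chloride (Cl[Se]c1ccccc1)
Why: The alkoxide/lactone-enolate dianion is selenenylated at C11, and selenoxide syn-elimination, which in trans-fused α-methyl lactones goes toward the methyl group, should give the exo-methylene; no other enolisable ester is present at this stage.

Step 23
Reactants: 40 hydroxy bis-lactone
Product: 41 C2 acetate
Conditions: Ac2O, DMAP, pyridine, CH2Cl2, rt
Reagents that add atoms: acetic anhydride (CC(=O)OC(C)=O)
Why: DMAP-catalysed acylation of the only free hydroxyl (C2); the primary alcohol is still silylated.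

Step 24
Reactants: 41 acetate
Product: 42 CNP0299458.1 (target)
Conditions: HF·pyridine, THF/pyridine, 0 °C → rt
Reagents that add atoms: none
Why: Buffered fluoride should cleave the Si–O bond without acyl migration or Michael addition to the α-methylene lactone.

**Compound list**

1 | (S)-citronellal, (3S)-3,7-dimethyloct-6-enal | O=CC[C@@H](C)CCC=C(C)C | starting material
2 | 2-[(2S)-2,6-dimethylhept-5-en-1-yl]-1,3-dithiane | C1(SCCCS1)C[C@@H](C)CCC=C(C)C | intermediate
3 | bromoacetaldehyde diethyl acetal | CCOC(CBr)OCC | starting material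
4 | 2-(2,2-diethoxyethyl)-2-[(2S)-2,6-dimethylhept-5-en-1-yl]-1,3-dithiane | CCOC(CC1(SCCCS1)C[C@@H](C)CCC=C(C)C)OCC | intermediate
5 | {2-[(2S)-2,6-dimethylhept-5-en-1-yl]-1,3-dithian-2-yl}acetaldehyde | O=CCC1(SCCCS1)C[C@@H](C)CCC=C(C)C | intermediate
6 | methyl 4-oxobutanoate | COC(=O)CCC=O | starting material
7 | methyl (3S,4S)-5-{2-[(2S)-2,6-dimethylhept-5-en-1-yl]-1,3-dithian-2-yl}-3-formyl-4-hydroxypentanoate (anti aldol) | O=C[C@@H](CC(=O)OC)[C@@H](O)CC1(SCCCS1)C[C@@H](C)CCC=C(C)C | intermediate
8 | (2S,3S)-2-({2-[(2S)-2,6-dimethylhept-5-en-1-yl]-1,3-dithian-2-yl}methyl)-5-oxooxolane-3-carbaldehyde (2,3-cis) | O=C[C@H]1CC(=O)O[C@H]1CC2(SCCCS2)C[C@@H](C)CCC=C(C)C | intermediate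
9 | (2S,3S)-2-[(4S)-4,8-dimethyl-2-oxonon-7-en-1-yl]-5-oxooxolane-3-carbaldehyde | O=C[C@H]1CC(=O)O[C@H]1CC(=O)C[C@@H](C)CCC=C(C)C | intermediate
10 | (3aR,7aS)-5-[(2S)-6-methylhept-5-en-2-yl]-3a,7a-dihydro-1-benzofuran-2,6(3H,7H)-dione (cis-fused) | O=C1C[C@@H]2OC(=O)C[C@@H]2C=C1[C@@H](C)CCC=C(C)C | intermediate
11 | (4S)-4-[(3aR,7aS)-2,6-dioxo-2,3,3a,6,7,7a-hexahydro-1-benzofuran-5-yl]pentanal | O=C1C[C@@H]2OC(=O)C[C@@H]2C=C1[C@@H](C)CCC=O | intermediate
12 | (3aR,7aS)-5-[(2S)-5-hydroxypentan-2-yl]-3a,7a-dihydro-1-benzofuran-2,6(3H,7H)-dione | O=C1C[C@@H]2OC(=O)C[C@@H]2C=C1[C@@H](C)CCCO | intermediate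
13 | tert-butyldiphenylsilyl ether of 12 | O=C1C[C@@H]2OC(=O)C[C@@H]2C=C1[C@@H](C)CCCO[Si](c1ccccc1)(c1ccccc1)C(C)(C)C | intermediate
14 | (3aR,7aS)-5-[(2S)-5-(tert-butyldiphenylsilyloxy)pentan-2-yl]-6-methylidene-3a,6,7,7a-tetrahydro-1-benzofuran-2(3H)-one (13-nor left half) | C=C1C[C@@H]2OC(=O)C[C@@H]2C=C1[C@@H](C)CCCO[Si](c1ccccc1)(c1ccccc1)C(C)(C)C | intermediate
15 | (S)-(+)-carvone | O=C1C(C)=CC[C@H](C(C)=C)C1 | starting material
16 | tert-butyldimethylsilyl dienol ether of 15 (1-silyloxy-2-methyl-5-isopropenylcyclohexa-1,3-diene) | CC(C)(C)[Si](C)(C)OC1=C(C)C=C[C@H](C(C)=C)C1 | intermediate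
17 | (4R,5S)-4-hydroxy-2-methyl-5-(prop-1-en-2-yl)cyclohex-2-en-1-one (OH trans to isopropenyl) | O=C1C(C)=C[C@@H](O)[C@H](C(C)=C)C1 | intermediate
18 | 5-(1-hydroxypropan-2-yl)-2-methylcyclohex-2-ene-1,4-diol (4-OH trans to the side chain, ring centres as in 17; C1 and side-chain CH as mixtures) | OC1C(C)=C[C@@H](O)[C@H](C(C)CO)C1 | intermediate
19 | 3,6-dimethyl-3,3a,4,7a-tetrahydro-1-benzofuran-2,5-dione, 3a,7a-trans-fused (C3 mixture) | O=C1C(C)=C[C@H]2OC(=O)C(C)[C@@H]2C1 | intermediate
20 | 5-trimethylsilyloxy enol ether of the 6,7-dihydro derivative of 19 (enol double bond toward the methyl-bearing carbon) | C[Si](C)(C)OC1=C(C)C[C@H]2OC(=O)C(C)[C@@H]2C1 | intermediate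
21 | siloxycyclopropane from 20 (CH2 across the enol double bond) | C[Si](C)(C)OC12CC1(C)C[C@H]3OC(=O)C(C)[C@@H]3C2 | intermediate
22 | ring-expanded β-chloro ketone (Cl and methyl on C10, ketone at C5) | O=C1CC(C)(Cl)C[C@H]2OC(=O)C(C)[C@@H]2C1 | intermediate
23 | 3,7-dimethyl-3,3a,4,8a-tetrahydro-2H-cyclohepta[b]furan-2,5(8H)-dione, trans-fused (C5 ketone, C1=C10 enone) | O=C1C=C(C)C[C@H]2OC(=O)C(C)[C@@H]2C1 | intermediate
24 | diphenylsilyl enol ether (O–C5=C1) with the C10 methyl set anti to the C8 oxygen | [SiH](c1ccccc1)(c1ccccc1)OC1=C[C@H](C)C[C@H]2OC(=O)C(C)[C@@H]2C1 | intermediate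
25 | C1-dimethoxymethyl C5 ketone | O=C1C(C(OC)OC)[C@H](C)C[C@H]2OC(=O)C(C)[C@@H]2C1 | intermediate
26 | C1-hydroxymethylidene C5 ketone | O=C1C(=CO)[C@H](C)C[C@H]2OC(=O)C(C)[C@@H]2C1 | intermediate
27 | ethyl bromoacetate | CCOC(=O)CBr | starting material
28 | ethyl ester of 29 | CCOC(=O)c1occ2[C@H](C)C[C@H]3OC(=O)C(C)[C@@H]3Cc12 | intermediate
29 | right-half furoic acid: furan fused at C1–C5 of the cycloheptane, CO2H (C3) on C4, C2–H, trans 8,12-lactone with 11-methyl, 10-methyl anti to the C8 oxygen | OC(=O)c1occ2[C@H](C)C[C@H]3OC(=O)C(C)[C@@H]3Cc12 | intermediate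
30 | acyl imidazolide of 29 | O=C(n1ccnc1)c1occ2[C@H](C)C[C@H]3OC(=O)C(C)[C@@H]3Cc12 | intermediate
31 | β-keto lactone: 14 acylated at C11′ by the furoyl group of 29 | C=C1C[C@@H]2OC(=O)C(C(=O)c3occ4[C@H](C)C[C@H]5OC(=O)C(C)[C@@H]5Cc34)[C@@H]2C=C1[C@@H](C)CCCO[Si](c1ccccc1)(c1ccccc1)C(C)(C)C | intermediate
32 | C11′-iodomethyl β-keto lactone (CH2I syn to H7′) | C=C1C[C@@H]2OC(=O)[C@](CI)(C(=O)c3occ4[C@H](C)C[C@H]5OC(=O)C(C)[C@@H]5Cc34)[C@@H]2C=C1[C@@H](C)CCCO[Si](c1ccccc1)(c1ccccc1)C(C)(C)C | intermediate
33 | 2-furylcarbinol from 32 (C3 epimers) | C=C1C[C@@H]2OC(=O)[C@](CI)(C(O)c3occ4[C@H](C)C[C@H]5OC(=O)C(C)[C@@H]5Cc34)[C@@H]2C=C1[C@@H](C)CCCO[Si](c1ccccc1)(c1ccccc1)C(C)(C)C | intermediate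
34 | trans-4-hydroxy-5-alkylcyclopent-2-enone (C4 ketone, C1=C5, 2-OH trans to C11′ on C3) still carrying CH2I | C=C1C[C@@H]2OC(=O)[C@](CI)([C@H]3[C@H](O)C4=C(C3=O)C[C@H]5C(C)C(=O)O[C@@H]5C[C@H]4C)[C@@H]2C=C1[C@@H](C)CCCO[Si](c1ccccc1)(c1ccccc1)C(C)(C)C | intermediate
35 | norbornan-4-one with free 2-OH (C13′–C1 bridge closed; H at C5 unassigned) | C=C1C[C@@H]2OC(=O)[C@@]3(C[C@@]45C(C(=O)[C@@H]3[C@@H]4O)C[C@H]3C(C)C(=O)O[C@@H]3C[C@H]5C)[C@@H]2C=C1[C@@H](C)CCCO[Si](c1ccccc1)(c1ccccc1)C(C)(C)C | intermediate
36 | N-tert-butyldimethylsilyl hydrazone of 35 at C4 | C=C1C[C@@H]2OC(=O)[C@@]3(C[C@@]45C(C(=NN[Si](C)(C)C(C)(C)C)[C@@H]3[C@@H]4O)C[C@H]3C(C)C(=O)O[C@@H]3C[C@H]5C)[C@@H]2C=C1[C@@H](C)CCCO[Si](c1ccccc1)(c1ccccc1)C(C)(C)C | intermediate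
37 | C4 vinyl iodide (C4=C5) | C=C1C[C@@H]2OC(=O)[C@@]3(C[C@@]45C(=C(I)[C@@H]3[C@@H]4O)C[C@H]3C(C)C(=O)O[C@@H]3C[C@H]5C)[C@@H]2C=C1[C@@H](C)CCCO[Si](c1ccccc1)(c1ccccc1)C(C)(C)C | intermediate
38 | C4-methyl norbornene with free 2-OH and 11,13-dihydro lactone | C=C1C[C@@H]2OC(=O)[C@@]3(C[C@@]45C(=C(C)[C@@H]3[C@@H]4O)C[C@H]3C(C)C(=O)O[C@@H]3C[C@H]5C)[C@@H]2C=C1[C@@H](C)CCCO[Si](c1ccccc1)(c1ccccc1)C(C)(C)C | intermediate
39 | C11 phenyl selenide of 38 | C=C1C[C@@H]2OC(=O)[C@@]3(C[C@@]45C(=C(C)[C@@H]3[C@@H]4O)C[C@H]3C(C)([Se]c6ccccc6)C(=O)O[C@@H]3C[C@H]5C)[C@@H]2C=C1[C@@H](C)CCCO[Si](c1ccccc1)(c1ccccc1)C(C)(C)C | intermediate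
40 | 2-hydroxy compound with the right-hand α-methylene lactone (silyl ether) | C=C1C[C@@H]2OC(=O)[C@@]3(C[C@@]45C(=C(C)[C@@H]3[C@@H]4O)C[C@H]3C(=C)C(=O)O[C@@H]3C[C@H]5C)[C@@H]2C=C1[C@@H](C)CCCO[Si](c1ccccc1)(c1ccccc1)C(C)(C)C | intermediate
41 | 1′-O-tert-butyldiphenylsilyl ether of the target | C=C1C[C@@H]2OC(=O)[C@@]3(C[C@@]45C(=C(C)[C@@H]3[C@@H]4OC(C)=O)C[C@H]3C(=C)C(=O)O[C@@H]3C[C@H]5C)[C@@H]2C=C1[C@@H](C)CCCO[Si](c1ccccc1)(c1ccccc1)C(C)(C)C | intermediate
42 | CNP0299458.1 | C=C1C[C@@H]2OC(=O)[C@@]3(C[C@@]45C(=C(C)[C@@H]3[C@@H]4OC(C)=O)C[C@H]3C(=C)C(=O)O[C@@H]3C[C@H]5C)[C@@H]2C=C1[C@@H](C)CCCO | target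

**Count and risks**

Total steps: 24. Longest linear sequence: 17 steps (15 → 42, steps 8–15 and 16–24); the left half contributes 7 steps (1 → 14).

Step 19. The conrotatory closure may show low or reversed torquoselectivity (the two trans-hydroxycyclopentenones lead to different norbornanes), the neopentyl-type carbinol may ionise slowly, and 34 may dehydrate or the iodide be reduced before ring closure. The fallback separates the two events and puts the first under catalyst control. Setting out from 33, the rearrangement is run alone with a chiral BINOL-derived phosphoric acid in wet toluene and the wanted diastereomer of 34 is isolated. It is silylated (Et3SiOTf, 2,6-lutidine) to the triethylsilyl ether of 34 F1, which can no longer dehydrate. F1 is cyclised with Bu3SnH/AIBN in benzene at high dilution to the triethylsilyl ether of 35 F2, and PPTS/MeOH removes the triethylsilyl group to return to the route at 35.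

Step 17. The ambident enolate may alkylate on oxygen, react sluggishly with CH2I2, or give some of the C11′ epimer. The fallback replaces the SN2 alkylation by a reversible, C-selective aldol with formaldehyde. Setting out from 31, aqueous CH2O/KHCO3 in THF should give the C11′-hydroxymethyl β-keto lactone F3 from the convex face; Appel-type iodination (PPh3, I2, imidazole, toluene, 60 °C) then returns to the route at 32.

Step 8. Oxidation of the dienol ether may occur at the wrong site (α-attack at the methyl-bearing carbon or epoxidation of the isopropenyl group), and the silyl ether may hydrolyse before it is oxidised. The fallback replaces the epoxidation by a cycloaddition that only the 1,3-diene can undergo. Setting out from 15, the dienol ether 16 is isolated by non-aqueous work-up and photo-oxygenated (O2, tetraphenylporphyrin, visible light, CH2Cl2, −78 °C) to the bridged endoperoxide F4, singlet oxygen adding anti to the isopropenyl group. Zn/AcOH cleaves the O–O bond and the silyl hemiketal collapses to the enone, returning to the route at 17.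

Further compounds
F1 | step 19 | triethylsilyl ether of 34 | C=C1C[C@@H]2OC(=O)[C@](CI)([C@H]3[C@H](O[Si](CC)(CC)CC)C4=C(C3=O)C[C@H]5C(C)C(=O)O[C@@H]5C[C@H]4C)[C@@H]2C=C1[C@@H](C)CCCO[Si](c1ccccc1)(c1ccccc1)C(C)(C)C
F2 | step 19 | triethylsilyl ether of 35 | C=C1C[C@@H]2OC(=O)[C@@]3(C[C@@]45C(C(=O)[C@@H]3[C@@H]4O[Si](CC)(CC)CC)C[C@H]3C(C)C(=O)O[C@@H]3C[C@H]5C)[C@@H]2C=C1[C@@H](C)CCCO[Si](c1ccccc1)(c1ccccc1)C(C)(C)C
F3 | step 17 | C11′-hydroxymethyl β-keto lactone | C=C1C[C@@H]2OC(=O)[C@](CO)(C(=O)c3occ4[C@H](C)C[C@H]5OC(=O)C(C)[C@@H]5Cc34)[C@@H]2C=C1[C@@H](C)CCCO[Si](c1ccccc1)(c1ccccc1)C(C)(C)C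
F4 | step 8 | 1-silyloxy-2,3-dioxabicyclo[2.2.2]oct-5-ene endoperoxide of 16 (peroxide bridge anti to isopropenyl) | CC(C)(C)[Si](C)(C)O[C@]12OO[C@H](C=C1C)[C@H](C(C)=C)C2
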